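## Retrosynthetic overview
1. Komaroviquinone comes from a 7,10-hemiketal-bridged trimethoxyarene by CAN unmasking. The seven-membered ring B and the hemiketal form together when an aryllithium adds intramolecularly to a γ-lactone carbonyl (C7).
2. Aromatic ring C is built by the thermal 4π-ring-opening/6π-closure cascade of a 4-alkenyl-4-hydroxycyclobutenone. That cyclobutenone comes from a 2-lithioallyl lactone plus 3-isopropyl-4-methoxysquarate.
3. The ring A lactone (quaternary C10–O, C20 arm) comes from 2-bromoallyl-indium addition to a keto ester; only the cis-fused lactone can close. The C5 stereocentre comes from (S)-limonene, and C10 and C7 follow from it.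
4. Ring A ketone: limonene is ozonolysed, closed by aldol, and gem-dimethylated with a cuprate. The ketone is then moved from C2 to C10 (Wharton 1,3-transposition).
5. Ring order: A (aldol), lactone, C (electrocyclization), B (ArLi), quinone (CAN).

Assumption: the amine-mediated aldol closes onto the acetyl carbonyl rather than the chain ketone, and the squarate adds at the carbonyl next to the C–OMe carbon.

## Route

**Step 1**
Reactants: 1 (S)-(−)-limonene
Product: 2 (3S)-3-acetyl-6-oxoheptanal
Conditions: O3 (2.5 equiv), CH2Cl2/MeOH, −78 °C; then Me2S, −78 °C → rt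
Reagents that add atoms: ozone, [O-][O+]=O
Why: Ozonolysis cleaves both alkenes (loss of CH2O), and the C4 stereocentre of limonene is untouched and becomes C5 of the target.

**Step 2**
Reactants: 2
Product: 3 (3S)-3-acetyl-6-oxoheptanoic acid
Conditions: NaClO2, NaH2PO4, 2-methyl-2-butene, t-BuOH/H2O, rt
Reagents that add atoms: sodium chlorite, [Na+].[O-]Cl=O
Why: Pinnick oxidation is selective for the aldehyde over the two ketones, and it prevents the 5-membered-ring aldol of the keto-aldehyde.

**Step 3**
Reactants: 3
Product: 4 methyl (3S)-3-acetyl-6-oxoheptanoate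
Conditions: TMSCHN2, MeOH/PhMe, 0 °C
Reagents that add atoms: trimethylsilyldiazomethane, C[Si](C)(C)[CH-][N+]#N
Why: Mild methylation of the acid without disturbing the ketones.

**Step 4**
Reactants: 4
Product: 5 methyl 2-[(1S)-2-methyl-4-oxocyclohex-2-en-1-yl]acetate
Conditions: pyrrolidine (0.3 equiv), AcOH (0.3 equiv), THF, 50 °C
Reagents that add atoms: none
Why: Intramolecular Robinson-type aldol condensation. The enamine forms at the unhindered chain ketone and attacks the acetyl carbonyl, closing ring A. C5 is γ to the enone carbonyl and is not disturbed.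

**Step 5**
Reactants: 5
Product: 6 methyl 2-[(1S)-2,2-dimethyl-4-oxocyclohexyl]acetate
Conditions: Me2CuLi (from CuI/MeLi), TMSCl, THF, −78 → −20 °C
Reagents that add atoms: lithium dimethylcuprate, C[Cu-]C.[Li+]
Why: 1,4-Addition to the β-methyl enone creates the C4 gem-dimethyl centre. This centre is not a stereocentre, so C5 is unaffected.

**Step 6**
Reactants: 6
Product: 7 methyl 2-[(1R)-6,6-dimethyl-4-oxocyclohex-2-en-1-yl]acetate
Conditions: IBX (1.3 equiv), DMSO, 70 °C
Reagents that add atoms: none
Why: Dehydrogenation can only go toward C1–C10 because C4 is quaternary, so the product is a single enone. The descriptor changes from S to R only through CIP priorities.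

**Step 7**
Reactants: 7
Product: 8 methyl 2-[(2S)-3,3-dimethyl-5-oxo-7-oxabicyclo[4.1.0]heptan-2-yl]acetate (epoxide anti to the side chain, bridgehead stereo undefined)
Conditions: 30% H2O2, K2CO3, MeOH, 0 °C
Reagents that add atoms: hydrogen peroxide, OO
Why: Nucleophilic (Weitz–Scheffer) epoxidation of the enone. The new epoxide stereocentres are destroyed in the next step.

**Step 8**
Reactants: 8
Product: 9 methyl 2-[(1S)-2-hydroxy-6,6-dimethylcyclohex-3-en-1-yl]acetate
Conditions: N2H4·H2O (3 equiv), AcOH (cat.), MeOH, 0 → 20 °C
Reagents that add atoms: none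
Why: Wharton transposition of the α,β-epoxy ketone moves the oxygen from C2 to C10 and the alkene to C1=C2. C5 is untouched.

**Step 9**
Reactants: 9
Product: 10 methyl 2-[(1S)-6,6-dimethyl-2-oxocyclohex-3-en-1-yl]acetate
Conditions: Dess–Martin periodinane, NaHCO3, CH2Cl2, rt
Reagents that add atoms: none
Why: Oxidation of the allylic alcohol removes the transient C10 carbinol stereocentre and puts the ketone at C10.

**Step 10**
Reactants: 10
Product: 11 methyl 2-[(1S)-2,2-dimethyl-6-oxocyclohexyl]acetate
Conditions: H2 (1 atm), 10% Pd/C, EtOAc, rt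
Reagents that add atoms: none
Why: Conjugate C=C reduction under neutral conditions, so no epimerisation α to the ketone.

**Step 11**
Reactants: 11
Product: 12 (3aS,7aS)-7a-(2-bromoprop-2-en-1-yl)-4,4-dimethylhexahydro-1-benzofuran-2(3H)-one
Conditions: 2,3-dibromopropene (3 equiv), In powder (3 equiv), THF/sat. aq. NH4Cl, rt; p-TsOH (cat.) if needed to finish lactonization
Reagents that add atoms: 2,3-dibromopropene, C=C(Br)CBr
Why: Barbier-type 2-bromoallylindium 1,2-addition installs C20 and the tertiary alkoxide at C10. Only the alkoxide cis to the C5 side chain lactonizes (loss of MeOH), so the cis-fused lactone sets C10 relative to C5 and the trans isomer is removed.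

**Step 12**
Reactants: 13 dimethyl squarate
Product: 14 4-hydroxy-4-isopropyl-2,3-dimethoxycyclobut-2-en-1-one
Conditions: iPrLi, THF, −78 °C
Reagents that add atoms: isopropyllithium, CC(C)[Li]
Why: 1,2-Addition of the organolithium to a squarate ester carbonyl.

**Step 13**
Reactants: 14
Product: 15 3-isopropyl-4-methoxycyclobut-3-ene-1,2-dione
Conditions: TFAA, CH2Cl2, −78 °C → rt; then H2O
Reagents that add atoms: water, O (TFAA is only an activator)
Why: Acylation and ionisation of the tertiary alcohol, then hydrolysis of one enol ether, gives the 3-alkyl-4-methoxy dione. Its vinylogous-ester carbonyl, next to the C–iPr carbon, is the deactivated one.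

**Step 14**
Reactants: 12 and 15
Product: 16 (3aS,7aS)-7a-[2-(1-hydroxy-3-isopropyl-2-methoxy-4-oxocyclobut-2-en-1-yl)prop-2-en-1-yl]-4,4-dimethylhexahydro-1-benzofuran-2(3H)-one
Conditions: t-BuLi (2.1 equiv), THF/Et2O/pentane, −100 °C, 15 min; then 15 (1.3 equiv), −100 → −78 °C; aq. NH4Cl
Reagents that add atoms: none (t-BuLi only performs Br/Li exchange)
Why: The vinyl bromide gives a 2-lithioalkene that adds to the more electrophilic squarate carbonyl, the one next to the C–OMe carbon. This puts the carbinol next to C12 (OMe) and the ketene-forming carbonyl next to C13 (iPr). The new carbinol stereocentre is destroyed in the next step.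

**Step 15 (key step)**
Reactants: 16
Product: 17 (3aS,7aS)-7a-[(2,5-dihydroxy-4-isopropyl-3-methoxyphenyl)methyl]-4,4-dimethylhexahydro-1-benzofuran-2(3H)-one
Conditions: PhMe, 110 °C, 2 h, Ar
Reagents that add atoms: none
Why: Moore/Liebeskind cascade. Conrotatory 4π ring opening gives a vinylketene, 6π closure onto the 1,1-disubstituted alkene forms the C8–C14 bond, and tautomerisation gives the hydroquinone with OMe at C12, iPr at C13, and the one free ring C–H at C8.

**Step 16**
Reactants: 17
Product: 18 (3aS,7aS)-7a-[(4-isopropyl-2,3,5-trimethoxyphenyl)methyl]-4,4-dimethylhexahydro-1-benzofuran-2(3H)-one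
Conditions: Me2SO4, K2CO3, acetone, reflux
Reagents that add atoms: dimethyl sulfate, COS(=O)(=O)OC
Why: O-Methylation protects the hydroquinone as the trimethyl ether. The lactone leaves the tertiary oxygen acylated, so it is not methylated.

**Step 17**
Reactants: 18
Product: 19 (3aS,7aS)-7a-[(6-bromo-4-isopropyl-2,3,5-trimethoxyphenyl)methyl]-4,4-dimethylhexahydro-1-benzofuran-2(3H)-one
Conditions: NBS, MeCN, 0 °C
Reagents that add atoms: N-bromosuccinimide, O=C1CCC(=O)N1Br
Why: Electrophilic bromination of this electron-rich arene occurs only at C8, the sole aromatic C–H.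

**Step 18**
Reactants: 19
Product: 20 trimethoxy bridged hemiketal (7-hydroxy-7,10-epoxy icetexane, 11,12,14-OMe)
Conditions: t-BuLi (2.1 equiv), THF, −100 → −50 °C; then aq. NH4Cl
Reagents that add atoms: none
Why: Br/Li exchange at C8 is followed by intramolecular addition of the aryllithium to the lactone C7 carbonyl. This closes the seven-membered ring B, and the tertiary alkoxide at C10 adds back to give the bridged 7,10-hemiketal. C7 can adopt only one configuration within the bridged bicycle, so it is set by C5 and C10.

**Step 19**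
Reactants: 20
Product: 21 komaroviquinone
Conditions: CAN (3 equiv), MeCN/H2O (3:1), 0 °C
Reagents that add atoms: water, O
Why: The 1,4-dimethoxy pair (C11, C14) is oxidised to the quinone with loss of two MeOH, and the C12 OMe is retained.

## Compound list
1 | (S)-(−)-limonene | C=C(C)[C@@H]1CC=C(C)CC1 | starting material
2 | (3S)-3-acetyl-6-oxoheptanal | CC(=O)[C@H](CC=O)CCC(C)=O | intermediate
3 | (3S)-3-acetyl-6-oxoheptanoic acid | CC(=O)[C@H](CC(=O)O)CCC(C)=O | intermediate
4 | methyl (3S)-3-acetyl-6-oxoheptanoate | CC(=O)[C@H](CC(=O)OC)CCC(C)=O | intermediate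
5 | methyl 2-[(1S)-2-methyl-4-oxocyclohex-2-en-1-yl]acetate | CC1=CC(=O)CC[C@H]1CC(=O)OC | intermediate
6 | methyl 2-[(1S)-2,2-dimethyl-4-oxocyclohexyl]acetate | COC(=O)C[C@H]1C(C)(C)CC(=O)CC1 | intermediate
7 | methyl 2-[(1R)-6,6-dimethyl-4-oxocyclohex-2-en-1-yl]acetate | COC(=O)C[C@H]1C(C)(C)CC(=O)C=C1 | intermediate
8 | methyl 2-[(2S)-3,3-dimethyl-5-oxo-7-oxabicyclo[4.1.0]heptan-2-yl]acetate | COC(=O)C[C@H]1C(C)(C)CC(=O)C2OC12 | intermediate
9 | methyl 2-[(1S)-2-hydroxy-6,6-dimethylcyclohex-3-en-1-yl]acetate | COC(=O)C[C@H]1C(C)(C)CC=CC1O | intermediate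
10 | methyl 2-[(1S)-6,6-dimethyl-2-oxocyclohex-3-en-1-yl]acetate | COC(=O)C[C@H]1C(C)(C)CC=CC1=O | intermediate
11 | methyl 2-[(1S)-2,2-dimethyl-6-oxocyclohexyl]acetate | COC(=O)C[C@H]1C(C)(C)CCCC1=O | intermediate
12 | (3aS,7aS)-7a-(2-bromoprop-2-en-1-yl)-4,4-dimethylhexahydro-1-benzofuran-2(3H)-one | C=C(Br)C[C@@]12CCCC(C)(C)[C@@H]1CC(=O)O2 | intermediate
13 | dimethyl squarate | COC1=C(OC)C(=O)C1=O | starting material
14 | 4-hydroxy-4-isopropyl-2,3-dimethoxycyclobut-2-en-1-one | COC1=C(OC)C(=O)C1(O)C(C)C | intermediate
15 | 3-isopropyl-4-methoxycyclobut-3-ene-1,2-dione | CC(C)C1=C(OC)C(=O)C1=O | intermediate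
16 | cyclobutenone adduct (name in Step 14) | COC1=C(C(C)C)C(=O)C1(O)C(=C)C[C@@]23CCCC(C)(C)[C@@H]2CC(=O)O3 | intermediate
17 | hydroquinone lactone (name in Step 15) | C(c1cc(O)c(C(C)C)c(OC)c1O)[C@@]23CCCC(C)(C)[C@@H]2CC(=O)O3 | intermediate
18 | trimethoxyarene lactone (name in Step 16) | C(c1cc(OC)c(C(C)C)c(OC)c1OC)[C@@]23CCCC(C)(C)[C@@H]2CC(=O)O3 | intermediate
19 | aryl bromide lactone (name in Step 17) | C(c1c(Br)c(OC)c(C(C)C)c(OC)c1OC)[C@@]23CCCC(C)(C)[C@@H]2CC(=O)O3 | intermediate
20 | trimethoxy bridged hemiketal | COc1c(C(C)C)c(OC)c2c(c1OC)C[C@@]34CCCC(C)(C)[C@@H]3C[C@]2(O)O4 | intermediate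
21 | komaroviquinone | COC1=C(C(C)C)C(=O)C2=C(C[C@@]34CCCC(C)(C)[C@@H]3C[C@]2(O)O4)C1=O | target

## Step count
Total steps: 19 (one convergent squarate arm of 2 steps, Steps 12–13). Longest linear sequence: 17 steps (1 → 11, then 14 → 19).

## Three steps most likely to fail
1. **Step 14 (vinyllithium formed with the lactone present).** The lithioalkene could attack the lactone intramolecularly (5-exo) before the squarate is added. Fallback: open lactone 12 with LiOH to the lithium carboxylate/alkoxide dianion, which is inert to RLi, do the Br/Li exchange and squarate addition on that, and re-lactonize with TsOH during or after the thermolysis.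
2. **Step 18 (seven-membered-ring aryllithium closure).** Intramolecular acylation could stall or give over-addition. Fallback: change to a Friedel–Crafts closure. Open the lactone, protect C10–OH as the TES ether, make the acid chloride, cyclise onto C8–H of the trimethoxyarene with SnCl4, then deprotect to the hemiketal (no bromination needed).
3. **Step 4 (aldol regiochemistry).** Closure onto the chain ketone instead of the acetyl would give the wrong ring A. Fallback: use selective mono-ozonolysis of limonene to methyl limononate and close ring A by a Conia-ene-type carbocyclization of the ketone enol onto the isopropenyl group, giving 6 directly and avoiding the acetyl/aldol problem.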